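Locants used throughout: ring A is C1–C6 and ring B is C3, C4, C7–C11. C1 is the oxygen-bearing CH, C2 a CH2, C3 and C4 the fusion CH groups (C3 bonded to C11, C4 to C7), C5=C6 the alkene with a methyl on C6, C7 the CMe2 carbon, C8–C10 CH2 groups and C11 the C(CH3)OH carbon. The same locants are used for the monocyclic precursors (ring C1–C6, side chain C7–C11). In the benzo[7]annulene names of the bicyclic compounds, C1, C3, C4, C6 and C11 are positions 3, 4a, 9a, 2 and 5.

## Analysis of the target

Target 20 is the 3-hydroxy-4-methoxybenzoate of a himachalane-type diol: a cyclohexene (ring A) fused through C3–C4 to a cycloheptane (ring B). The four stereocentres C1, C3, C4 and C11 are all R. In relative terms H3 and H4 are anti (trans fusion), the C1 oxygen lies on the face of H3 and is therefore pseudoaxial on the ring A half-chair, and the C11 hydroxyl is cis to H3 across ring B, with its methyl cis to C2. The sensitive groups are the secondary allylic aryl ester (ionisation, allylic shift, hydrolysis), the tertiary alcohol (dehydration), the free phenol, and C4–H, which becomes epimerisable whenever a C1 ketone is conjugated to C5=C6. The synthesis is hard because each fusion methine is flanked by a fully substituted carbon (C7 or C11), ring B is seven-membered, and C1 must be set in the less accessible pseudoaxial sense far from the fusion. The route rests on one feature: C11 is a carbinol carbon bonded to C3, and C3 is beta to the C1 oxygen. With C1 as a ketone and C2=C3 as an alkene, the C3–C11 bond is the union of a ketone carbon with an enone beta carbon, which is exactly the bond a one-electron reductant makes.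

## Retrosynthetic reasoning

**Ester and silyl groups.** The C1–O acyl bond is cut last. Target 20 comes from the doubly silylated ester 19 by fluoride deprotection, and 19 from allylic alcohol 15 and the phenol-protected acid 18, itself one step from isovanillic acid 16. The cut is made here because the allylic ester would not survive enolate or hydride chemistry. The esterification is planned with inversion because hydride delivery to the C1 ketone gives the pseudoequatorial alcohol, whereas the target needs the pseudoaxial oxygen.

**C1–H.** Alcohol 15 goes back to enone 14 by 1,2-reduction. This leaves C1 as a carbonyl for all earlier steps, where it activates C6 and C5.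

**C5=C6 and C6–CH3.** Enone 14 is taken back through silyl enol ether 13 and methyl ketone 12 to the silyl-protected bicyclic ketone 10. The C6–CH3 bond and the alkene are cut here rather than carried from the start, because a methyl-free ring A keeps the precursor of the ring closure prochiral and free of extra stereochemical variables. The forward steps have to enolise the C1 ketone toward C6 and away from the ring fusion, once kinetically (methylation) and once under equilibrium (desaturation).

**C3–C11, the central cut.** Ketone 10 is the silyl ether of hydroxy ketone 9, and 9 is opened between C3 and C11 to give keto enone 8. Cutting here removes ring B, two stereocentres and the tertiary alcohol in one stroke and leaves a monocyclic compound with a single stereocentre. No other bond of ring B does this. C4–C7 would require a quaternary centre to be formed in the closure, and C10–C11 would leave the C3 and C4 relationship to be built first. The forward reaction is a reductive closure with a divalent samarium reagent. It must form the bond on the C3 face anti to the side chain and keep the metal-bound oxygen turned away from the enone.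

**C2=C3 and the C4 stereocentre.** Keto enone 8 comes from its ketal 7, and 7 from the enantioenriched silyl enol ether 6 by Saegusa oxidation. Enol ether 6 arises from the achiral 4-substituted cyclohexanone 5 by enantioselective deprotonation. This places the only stereocentre of the precursor by desymmetrisation, and the bulky tert-alkyl substituent at C4 is the best case for that reaction.

**Ring A and the aryl–C7 bond.** Cyclohexanone 5 is the partial hydrogenation product of phenol ketal 4, made from keto phenol 3. Keto phenol 3 is cut at the aryl–C7 bond into phenol 1 and 6-methylhept-5-en-2-one 2. The tertiary cation of 2 carries exactly the C7–C11 chain with its methyl ketone, so the whole carbon skeleton of 8 comes from two commodity chemicals in one Friedel–Crafts step.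

## Alternatives that were turned down

Alternative 1: Ring A is cut at C4–C5 and ring B is kept as a cycloheptenone. The precursor A1 is a 2-substituted 4,4-dimethylcyclohept-2-enone whose side chain carries the silylated C1 carbinol and a Z vinyl iodide at C5. In the forward step a radical chain converts the iodide into the C5 vinyl radical, which closes 6-endo onto the enone beta carbon C4. The alpha-keto radical at C3 then takes up hydrogen to give ketone A2, and the C11 carbinol would follow by methyl addition to the ketone.
- For: C1 is configured before the closure, so the ester can be made with retention and no inversion step is needed. C3 is alpha to the C11 ketone in A2, so the ring fusion can be equilibrated. On this point the alternative is stronger than the chosen route, which fixes C3 irreversibly.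
- Against: C4 is neopentylic next to C7, and its configuration would be induced only remotely from C1. The C11 stereocentre is left to a late methyl addition to a hindered, enolisable ketone of uncertain facial preference. A1 needs a separately built cycloheptenone and a stereodefined vinyl iodide.
- Comparison: the chosen route sets C3 and C11 in one bond-forming event from a precursor six steps from commodity materials. In exchange for the lost equilibration handle it offers a short, reliable approach that concentrates the risk in one step.

Alternative 2: Both rings are cut at once, back to the acyclic diphosphate A3 ((2E,6E)-farnesyl diphosphate). In the forward step a class 1 sesquiterpene synthase ionises A3 and closes C4–C7. After a hydride shift it closes C3–C4, and the C11 cation is hydrated to give the 1-deoxy alcohol A4.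
- For: one step would build both rings, three stereocentres and the alkene under enzyme control. In step economy and absolute stereocontrol nothing in the chosen route matches this.
- Against: the route needs an expressed enzyme with exactly this product profile (trans fusion, 11R hydration), which is not a purchasable reagent and cannot be argued from structure. A4 lacks the C1 oxygen, so a late allylic C–H oxidation would have to pick C1 over the C4 methine and the C6 methyl and deliver the pseudoaxial epimer.
- Comparison: the chosen route is longer, but every step can be defended mechanistically with ordinary reagents. It also carries the C1 oxygen from the first step as the carbonyl that drives all later ring A chemistry.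

Alternative 3: Ring B is cut at C4–C7 and the ester C1–O bond in the same operation. The precursor A5 is a ring A 1,3-diene (C1=C6–C5=C4) bearing at C3 the C11 trifluoroacetate and a chain ending in the tertiary C7 chloride. In the forward step the monovalent silver salt A6 of the acetyl-protected acid removes chloride, the C7 cation attacks the diene terminus C4, and the carboxylate captures the allyl cation at C1 to give the protected target A7.
- For: it is the most convergent plan. Ring closure, the C4 centre and the ester arrive together, and no separate esterification or inversion is needed, which is better than the chosen endgame.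
- Against: three selectivities must hold at once with no controlling element. The tertiary cation must cyclise rather than lose a proton or be captured directly by the carboxylate. C4 must form trans to the C3 substituent. The ion pair must collapse at C1 rather than C5 and on the pseudoaxial face. In addition, the C3 and C11 pair of A5 has to be made beforehand by other stereocontrolled chemistry, and the cyclohexadiene is prone to isomerisation and aromatisation.
- Comparison: the chosen route spends more steps after ring closure, but it separates the stereochemical problems and solves C1 by a reduction and inversion sequence with predictable outcomes.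

Key step: step 7

Assumption: the sense of the enantioselective deprotonation in step 4 is taken to follow that of 4-tert-butylcyclohexanone, where the (S,S)-amide leads to the (R)-enol silane; if the side chain reversed it, the (R,R)-amine would be used.

## Route

Step 1
Reactants: 1 phenol; 2 6-methylhept-5-en-2-one
Product: 3 6-(4-hydroxyphenyl)-6-methylheptan-2-one
Conditions: AlCl3 (3 equiv), 1 (2 equiv), CH2Cl2, 0 °C to rt; aq. HCl work-up
Reagents that add atoms: none
Why: Friedel–Crafts alkylation: protonation of the trisubstituted alkene gives the tertiary C7 cation, which attacks the para position because ortho attack by a tert-alkyl electrophile is hindered; AlCl3 bound to the ketone oxygen keeps the carbonyl from trapping the cation, and alkylation of arenes by this enone is a known reaction type.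

Step 2
Reactants: 3 6-(4-hydroxyphenyl)-6-methylheptan-2-one
Product: 4 4-[2-methyl-5-(2-methyl-1,3-dioxolan-2-yl)pentan-2-yl]phenol
Conditions: ethylene glycol (3 equiv), p-toluenesulfonic acid monohydrate (cat.), toluene, reflux, Dean–Stark
Reagents that add atoms: ethylene glycol, OCCO
Why: Acid-catalysed ketalisation with azeotropic removal of water; the phenol is inert, and the dioxolane masks the methyl ketone against hydrogenation and against the amide base of step 4.

Step 3
Reactants: 4 4-[2-methyl-5-(2-methyl-1,3-dioxolan-2-yl)pentan-2-yl]phenol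
Product: 5 4-[2-methyl-5-(2-methyl-1,3-dioxolan-2-yl)pentan-2-yl]cyclohexan-1-one
Conditions: H2 (5 bar), Pd/C, Na2CO3 (cat.), cyclohexane, 80 °C, stopped after uptake of 2 equiv H2
Reagents that add atoms: none
Why: Partial hydrogenation of a para-alkylphenol: on Pd/C the ring is reduced to the enol, which tautomerises to the cyclohexanone and is reduced further only slowly; the trace of base protects the ketal, and the product is achiral because C1 and C4 lie on a mirror plane.

Step 4
Reactants: 5 4-[2-methyl-5-(2-methyl-1,3-dioxolan-2-yl)pentan-2-yl]cyclohexan-1-one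
Product: 6 trimethyl({(4R)-4-[2-methyl-5-(2-methyl-1,3-dioxolan-2-yl)pentan-2-yl]cyclohex-1-en-1-yl}oxy)silane
Conditions: (S,S)-bis(1-phenylethyl)amine (1.2 equiv), n-BuLi (1.15 equiv), THF, −78 °C; TMSCl (5 equiv), then 5, −90 to −78 °C (in situ quench)
Reagents that add atoms: chlorotrimethylsilane, C[Si](C)(C)Cl
Why: Enantioselective deprotonation: the C2-symmetric lithium amide distinguishes the two enantiotopic axial alpha protons of the conformationally locked 4-tert-alkylcyclohexanone, and the enolate is silylated as it forms; this desymmetrisation makes C4 a stereocentre (R), with the level of induction expected to follow the 4-tert-butyl case, and any shortfall could be made up by recrystallising hydroxy ketone 9.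

Step 5
Reactants: 6 trimethyl({(4R)-4-[2-methyl-5-(2-methyl-1,3-dioxolan-2-yl)pentan-2-yl]cyclohex-1-en-1-yl}oxy)silane
Product: 7 (4R)-4-[2-methyl-5-(2-methyl-1,3-dioxolan-2-yl)pentan-2-yl]cyclohex-2-en-1-one
Conditions: Pd(OAc)2 (1.1 equiv), MeCN, rt
Reagents that add atoms: none
Why: Saegusa oxidation: the silyl enol ether gives an enolate of divalent palladium, and beta-hydride elimination from C3 places the C2=C3 alkene on the side fixed in step 4; C4 is untouched and the ketal tolerates the conditions.

Step 6
Reactants: 7 (4R)-4-[2-methyl-5-(2-methyl-1,3-dioxolan-2-yl)pentan-2-yl]cyclohex-2-en-1-one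
Product: 8 (4R)-4-(2-methyl-6-oxoheptan-2-yl)cyclohex-2-en-1-one
Conditions: 1 M aq. HCl, THF, 0 °C to rt
Reagents that add atoms: water, O
Why: Acid hydrolysis of the dioxolane frees the methyl ketone; dilute acid at room temperature is too mild to enolise the enone toward C4, so the stereocentre is kept.

Step 7
Reactants: 8 (4R)-4-(2-methyl-6-oxoheptan-2-yl)cyclohex-2-en-1-one
Product: 9 (4aR,5R,9aR)-5-hydroxy-5,9,9-trimethyl-1,2,4,4a,5,6,7,8,9,9a-decahydro-3H-benzo[7]annulen-3-one (trans-fused C1 ketone with C11 tertiary alcohol)
Conditions: SmI2 (2.5 equiv), HMPA (10 equiv), t-BuOH (2 equiv), THF, −78 to 0 °C, slow addition of 8 (final 0.01 M); aq. NH4Cl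
Reagents that add atoms: none
Why: SmI2 activated by HMPA (divalent samarium) transfers one electron to 8; the enone is the easier acceptor and the methyl ketone the intended ketyl site, but either radical anion leads to the same event, union of the carbonyl carbon C11 with the enone beta carbon C3. The alpha-keto radical so formed is reduced by a second SmI2 to the C1=C2 enolate of trivalent samarium, which t-BuOH protonates at C2, so no stereocentre arises there. The closest known reaction type is the SmI2 ketyl–olefin (carbonyl–enone) reductive cyclisation, for which seven-membered closures onto electron-poor alkenes are documented. Ring B closes in the 7-exo-trig mode (C3 inside and C2 outside the new ring); the gem-dimethyl group at C7 restricts the chain to folded rotamers, and high dilution holds back beta,beta-dimerisation and simple 1,4-reduction. C3 is controlled by C4: with the tert-alkyl anchor pseudoequatorial, bonding on the face anti to the C4–C7 bond places C11 and C7 both equatorial on ring A (trans fusion, 3R). C11 is controlled by the HMPA-solvated O–Sm group, which avoids the enone carbon C2 in the transition state and ends anti to it, that is cis to H3 (11R), the usual anti preference of these cyclisations under non-chelating conditions. The step therefore needs anti selectivity at both centres; the substrate supplies a locked pseudoequatorial anchor and a fully substituted, heavily solvated ketyl carbon that would be pressed against the C7 methyl groups and the axial C5–H in the competing pseudoaxial approach. Ring A by itself prefers axial bond formation, so the facial selectivity at C3 is the open point of the route and is treated as such at the end.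

Step 8
Reactants: 9 (4aR,5R,9aR)-5-hydroxy-5,9,9-trimethyl-1,2,4,4a,5,6,7,8,9,9a-decahydro-3H-benzo[7]annulen-3-one
Product: 10 (4aR,5R,9aR)-5,9,9-trimethyl-5-(triethylsilyloxy)-1,2,4,4a,5,6,7,8,9,9a-decahydro-3H-benzo[7]annulen-3-one
Conditions: TESOTf (1.3 equiv), 2,6-lutidine, CH2Cl2, −78 to 0 °C
Reagents that add atoms: triethylsilyl trifluoromethanesulfonate, CC[Si](CC)(CC)OS(=O)(=O)C(F)(F)F
Why: Silylation of the hindered tertiary alcohol with a silyl triflate; the ether removes the acidic proton before the enolate chemistry and adds bulk next to C2, and any silyl enol ether formed alongside is hydrolysed on aqueous work-up.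

Step 9
Reactants: 10 (4aR,5R,9aR)-5,9,9-trimethyl-5-(triethylsilyloxy)-1,2,4,4a,5,6,7,8,9,9a-decahydro-3H-benzo[7]annulen-3-one
Product: 12 (4aR,5R,9aR)-2,5,9,9-tetramethyl-5-(triethylsilyloxy)-1,2,4,4a,5,6,7,8,9,9a-decahydro-3H-benzo[7]annulen-3-one (C6 methyl ketone; both C6 epimers serve), via lithium enolate 11 (not isolated)
Conditions: LDA (1.1 equiv), THF, −78 °C; MeI (3 equiv), DMPU, −78 to −40 °C
Reagents that add atoms: iodomethane, CI
Why: Kinetic enolate alkylation: LDA removes the axial C6 proton in preference to the C2 proton, which is screened by the C3 substituent and its silyloxy-bearing C11, the same bias that directs enolisation of trans-fused 3-keto steroids away from the ring fusion; the configuration of the new C6 centre is irrelevant because C6 becomes sp2 in step 10.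

Step 10
Reactants: 12 (4aR,5R,9aR)-2,5,9,9-tetramethyl-5-(triethylsilyloxy)-1,2,4,4a,5,6,7,8,9,9a-decahydro-3H-benzo[7]annulen-3-one
Product: 13 [(4aR,5R,9aR)-2,5,9,9-tetramethyl-5-(triethylsilyloxy)-4,4a,5,6,7,8,9,9a-octahydro-1H-benzo[7]annulen-3-yl]oxy(trimethyl)silane (C1=C6 silyl enol ether)
Conditions: TMSCl (3 equiv), NaI (3 equiv), Et3N (4 equiv), MeCN, rt to 40 °C
Reagents that add atoms: chlorotrimethylsilane, C[Si](C)(C)Cl
Why: Equilibrating silyl enol ether formation with iodotrimethylsilane made in the flask gives the more substituted C1=C6 enol ether, which is also the one pointing away from the ring fusion; both C6 epimers of 12 converge on it.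

Step 11
Reactants: 13 [(4aR,5R,9aR)-2,5,9,9-tetramethyl-5-(triethylsilyloxy)-4,4a,5,6,7,8,9,9a-octahydro-1H-benzo[7]annulen-3-yl]oxy(trimethyl)silane
Product: 14 (4aR,5R,9aR)-2,5,9,9-tetramethyl-5-(triethylsilyloxy)-4,4a,5,6,7,8,9,9a-octahydro-3H-benzo[7]annulen-3-one (C5=C6 enone)
Conditions: Pd(OAc)2 (1.1 equiv), MeCN, rt to 40 °C
Reagents that add atoms: none
Why: Saegusa oxidation: the palladium enolate at C6 loses a syn beta hydrogen from C5 to give the conjugated endocyclic 2-methyl enone rather than the exocyclic methylene isomer; C4–H is now gamma to the carbonyl, so the product is kept away from base.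

Step 12
Reactants: 14 (4aR,5R,9aR)-2,5,9,9-tetramethyl-5-(triethylsilyloxy)-4,4a,5,6,7,8,9,9a-octahydro-3H-benzo[7]annulen-3-one
Product: 15 (3S,4aR,5R,9aR)-2,5,9,9-tetramethyl-5-(triethylsilyloxy)-4,4a,5,6,7,8,9,9a-octahydro-3H-benzo[7]annulen-3-ol (pseudoequatorial C1 alcohol)
Conditions: NaBH4, CeCl3·7H2O, MeOH, −78 to 0 °C
Reagents that add atoms: none
Why: Luche reduction: 1,2-selective hydride delivery along the axial trajectory, on the face of the axial H3, gives the pseudoequatorial (1S)-alcohol, the C1 epimer of what the ester needs; this is the intrinsic preference of a 2-methylcyclohexenone with no axial substituent at C3.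

Step 13
Reactants: 16 isovanillic acid (3-hydroxy-4-methoxybenzoic acid)
Product: 18 3-(tert-butyldimethylsilyloxy)-4-methoxybenzoic acid, via tert-butyldimethylsilyl ester 17 (not isolated)
Conditions: TBSCl (2.5 equiv), imidazole (5 equiv), DMF, rt; then AcOH–H2O–THF, rt
Reagents that add atoms: tert-butylchlorodimethylsilane, CC(C)(C)[Si](C)(C)Cl
Why: Exhaustive silylation followed by selective hydrolysis of the far more labile silyl ester leaves the phenol masked as its TBS ether, so that the Mitsunobu reaction cannot alkylate the phenolic oxygen.

Step 14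
Reactants: 15 (3S,4aR,5R,9aR)-2,5,9,9-tetramethyl-5-(triethylsilyloxy)-4,4a,5,6,7,8,9,9a-octahydro-3H-benzo[7]annulen-3-ol; 18 3-(tert-butyldimethylsilyloxy)-4-methoxybenzoic acid
Product: 19 (3R,4aR,5R,9aR)-2,5,9,9-tetramethyl-5-(triethylsilyloxy)-4,4a,5,6,7,8,9,9a-octahydro-3H-benzo[7]annulen-3-yl 3-(tert-butyldimethylsilyloxy)-4-methoxybenzoate
Conditions: PPh3 (2 equiv), DIAD (2 equiv), 18 (1.5 equiv), toluene, 0 °C to rt
Reagents that add atoms: none
Why: Mitsunobu esterification: the alkoxyphosphonium ion of the pseudoequatorial alcohol is displaced by the carboxylate in an SN2 step from the axial direction, which inverts C1 to R and puts the ester oxygen pseudoaxial, cis to H3; SN2' attack is disfavoured because C5 is screened by the C4 substituent.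

Step 15
Reactants: 19 (3R,4aR,5R,9aR)-2,5,9,9-tetramethyl-5-(triethylsilyloxy)-4,4a,5,6,7,8,9,9a-octahydro-3H-benzo[7]annulen-3-yl 3-(tert-butyldimethylsilyloxy)-4-methoxybenzoate
Product: 20 (3R,4aR,5R,9aR)-5-hydroxy-2,5,9,9-tetramethyl-4,4a,5,6,7,8,9,9a-octahydro-3H-benzo[7]annulen-3-yl 3-hydroxy-4-methoxybenzoate (CNP0210711.2)
Conditions: HF·pyridine, pyridine, THF, 0 °C to rt
Reagents that add atoms: none
Why: Fluoride-mediated desilylation removes the aryl TBS ether and the tertiary TES ether in one operation under buffered, non-nucleophilic conditions that leave the allylic ester and the tertiary alcohol intact.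

## Compound list

1 | phenol | Oc1ccccc1 | starting material
2 | 6-methylhept-5-en-2-one | CC(=O)CCC=C(C)C | starting material
3 | 6-(4-hydroxyphenyl)-6-methylheptan-2-one | CC(=O)CCCC(C)(C)c1ccc(O)cc1 | intermediate
4 | 4-[2-methyl-5-(2-methyl-1,3-dioxolan-2-yl)pentan-2-yl]phenol | CC1(CCCC(C)(C)c2ccc(O)cc2)OCCO1 | intermediate
5 | 4-[2-methyl-5-(2-methyl-1,3-dioxolan-2-yl)pentan-2-yl]cyclohexan-1-one | CC1(CCCC(C)(C)C2CCC(=O)CC2)OCCO1 | intermediate
6 | trimethyl({(4R)-4-[2-methyl-5-(2-methyl-1,3-dioxolan-2-yl)pentan-2-yl]cyclohex-1-en-1-yl}oxy)silane | C[Si](C)(C)OC1=CC[C@@H](CC1)C(C)(C)CCCC1(C)OCCO1 | intermediate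
7 | (4R)-4-[2-methyl-5-(2-methyl-1,3-dioxolan-2-yl)pentan-2-yl]cyclohex-2-en-1-one | O=C1C=C[C@@H](CC1)C(C)(C)CCCC1(C)OCCO1 | intermediate
8 | (4R)-4-(2-methyl-6-oxoheptan-2-yl)cyclohex-2-en-1-one | O=C1C=C[C@@H](CC1)C(C)(C)CCCC(C)=O | intermediate
9 | (4aR,5R,9aR)-5-hydroxy-5,9,9-trimethyl-1,2,4,4a,5,6,7,8,9,9a-decahydro-3H-benzo[7]annulen-3-one | O=C1C[C@@H]2[C@@H](CC1)C(C)(C)CCC[C@@]2(C)O | intermediate
10 | (4aR,5R,9aR)-5,9,9-trimethyl-5-(triethylsilyloxy)-1,2,4,4a,5,6,7,8,9,9a-decahydro-3H-benzo[7]annulen-3-one | O=C1C[C@@H]2[C@@H](CC1)C(C)(C)CCC[C@@]2(C)O[Si](CC)(CC)CC | intermediate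
11 | lithium (4aR,5R,9aR)-5,9,9-trimethyl-5-(triethylsilyloxy)-4,4a,5,6,7,8,9,9a-octahydro-1H-benzo[7]annulen-3-olate (C1=C6 enolate, not isolated) | [Li+].[O-]C=1C[C@@H]2[C@@H](CC=1)C(C)(C)CCC[C@@]2(C)O[Si](CC)(CC)CC | intermediate
12 | (4aR,5R,9aR)-2,5,9,9-tetramethyl-5-(triethylsilyloxy)-1,2,4,4a,5,6,7,8,9,9a-decahydro-3H-benzo[7]annulen-3-one (C6 left undefined, both epimers serve) | O=C1C[C@@H]2[C@@H](CC1C)C(C)(C)CCC[C@@]2(C)O[Si](CC)(CC)CC | intermediate
13 | [(4aR,5R,9aR)-2,5,9,9-tetramethyl-5-(triethylsilyloxy)-4,4a,5,6,7,8,9,9a-octahydro-1H-benzo[7]annulen-3-yl]oxy(trimethyl)silane | C[Si](C)(C)OC=1C[C@@H]2[C@@H](CC=1C)C(C)(C)CCC[C@@]2(C)O[Si](CC)(CC)CC | intermediate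
14 | (4aR,5R,9aR)-2,5,9,9-tetramethyl-5-(triethylsilyloxy)-4,4a,5,6,7,8,9,9a-octahydro-3H-benzo[7]annulen-3-one | O=C1C[C@@H]2[C@@H](C=C1C)C(C)(C)CCC[C@@]2(C)O[Si](CC)(CC)CC | intermediate
15 | (3S,4aR,5R,9aR)-2,5,9,9-tetramethyl-5-(triethylsilyloxy)-4,4a,5,6,7,8,9,9a-octahydro-3H-benzo[7]annulen-3-ol | O[C@H]1C[C@@H]2[C@@H](C=C1C)C(C)(C)CCC[C@@]2(C)O[Si](CC)(CC)CC | intermediate
16 | isovanillic acid (3-hydroxy-4-methoxybenzoic acid) | COc1ccc(C(=O)O)cc1O | starting material
17 | tert-butyldimethylsilyl 3-(tert-butyldimethylsilyloxy)-4-methoxybenzoate (not isolated) | COc1ccc(C(=O)O[Si](C)(C)C(C)(C)C)cc1O[Si](C)(C)C(C)(C)C | intermediate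
18 | 3-(tert-butyldimethylsilyloxy)-4-methoxybenzoic acid | COc1ccc(C(=O)O)cc1O[Si](C)(C)C(C)(C)C | intermediate
19 | (3R,4aR,5R,9aR)-2,5,9,9-tetramethyl-5-(triethylsilyloxy)-4,4a,5,6,7,8,9,9a-octahydro-3H-benzo[7]annulen-3-yl 3-(tert-butyldimethylsilyloxy)-4-methoxybenzoate | COc1ccc(C(=O)O[C@@H]2C[C@@H]3[C@@H](C=C2C)C(C)(C)CCC[C@@]3(C)O[Si](CC)(CC)CC)cc1O[Si](C)(C)C(C)(C)C | intermediate
20 | (3R,4aR,5R,9aR)-5-hydroxy-2,5,9,9-tetramethyl-4,4a,5,6,7,8,9,9a-octahydro-3H-benzo[7]annulen-3-yl 3-hydroxy-4-methoxybenzoate | COc1ccc(C(=O)O[C@@H]2C[C@@H]3[C@@H](C=C2C)C(C)(C)CCC[C@@]3(C)O)cc1O | target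

## Step count and least certain steps

Total: 15 steps. Longest linear sequence: 14 steps (steps 1–12, 14 and 15); step 13 is a one-step side branch.

**Step 7 (key step).** The most likely failure is poor facial selectivity at C3. Bond formation could occur on the face syn to the C4–C7 bond and give the cis-fused isomer, because pseudoaxial attack on the enone is what ring A prefers stereoelectronically and only the steric demand of the ketyl argues against it.

The fallback accepts the cis closure and corrects C4 afterwards. It sets out from ketone 5. Deprotonation with the (R,R)-amide and silylation give the (S)-enol silane F1. Saegusa oxidation gives the (S)-enone ketal F2, and hydrolysis the (S)-keto enone F3. The same SmI2 closure, now syn to the side chain, would give the cis-fused hydroxy ketone F4, which has C3 and C11 in the required absolute configuration and only C4 wrong. Silylation to the TES ether F5, methylation through the lithium enolate F6 to the methyl ketone F7, equilibrating silylation to the enol ether F8 and Saegusa oxidation lead to the cis-fused enone F9. In F9 the C4 hydrogen is gamma to the carbonyl. Equilibration through the extended enolate (DBU, toluene, 80 °C) should favour the trans isomer, the only one in which neither fully substituted carbon has to be axial on ring A. The fallback returns to the route at enone 14.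

**Step 1.** The likely failure is loss of chemoselectivity: the ketone may condense with the phenol or capture the C7 cation through its oxygen instead of standing by during the alkylation. The fallback takes the carbonyl out of play and sets out from 2. Reduction with NaBH4 gives 6-methylhept-5-en-2-ol F10. Acid-catalysed alkylation of 1 with F10 (CH3SO3H, excess 1, 60 °C) gives 4-(6-hydroxy-2-methylheptan-2-yl)phenol F11; any cyclic ether formed on the way ionises back to the same cation. Oppenauer oxidation (Al(OiPr)3, acetone, toluene, reflux), which leaves the phenol alone, returns to the route at 3.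

**Step 3.** The likely failure is over-reduction of the cyclohexanone to the cyclohexanol, since the selectivity of the partial hydrogenation depends on the catalyst batch and on where the uptake is stopped. The fallback sets out from 4. Exhaustive hydrogenation (H2, Rh/Al2O3, EtOAc) gives 4-[2-methyl-5-(2-methyl-1,3-dioxolan-2-yl)pentan-2-yl]cyclohexan-1-ol F12 as a cis and trans mixture, and Swern oxidation returns to the route at 5.

**Step 4.** The likely failure is incomplete enantioselection in the deprotonation, because the long side chain is not the tert-butyl group for which the amide was optimised, and all later stereocentres depend on this one. The fallback replaces desymmetrisation by resolution and sets out from 5. LDA and TMSCl (in situ quench) give the racemic enol silane F13, and Pd(OAc)2 the racemic enone ketal F14. Lithiated (S)-N,S-dimethyl-S-phenylsulfoximine adds to the carbonyl group to give diastereomeric adducts. The adduct of the (R)-enone, F15, is separated by chromatography and thermolysed in refluxing toluene, which returns to the route at 7.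

**Step 9.** The likely failure is loss of regiocontrol and over-alkylation: some enolisation toward C2, and proton exchange between enolate and product leading to dimethylation. The fallback avoids enolate alkylation and sets out from 10. TMSCl, NaI and Et3N give the C1=C6 silyl enol ether F16, and Saegusa oxidation the unmethylated enone F17. Iodination at the alpha carbon (I2, pyridine, CH2Cl2) gives the 6-iodo enone F18. Stille coupling with Me4Sn (PdCl2(PhCN)2, AsPh3, CuI, NMP) places the methyl group unambiguously at C6 and returns to the route at 14.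

**Step 14.** The likely failure is elimination to a ring A diene, or allylic transposition, in place of clean SN2 inversion, because the alkoxyphosphonium ion sits at a hindered allylic carbon. The fallback sets the C1 configuration by reagent control and esterifies with retention. It sets out from 14. Corey–Bakshi–Shibata reduction with (S)-1-methyl-3,3-diphenyltetrahydro-1H,3H-pyrrolo[1,2-c][1,3,2]oxazaborole and BH3·SMe2 is predicted to give the pseudoaxial (1R)-alcohol F19 if the alkene carbon C6 acts as the large group. Acylation of F19 with 18 (EDC·HCl, 4-(dimethylamino)pyridine, CH2Cl2) returns to the route at 19.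

## Further compounds

F1 | step 7 | trimethyl({(4S)-4-[2-methyl-5-(2-methyl-1,3-dioxolan-2-yl)pentan-2-yl]cyclohex-1-en-1-yl}oxy)silane | C[Si](C)(C)OC1=CC[C@H](CC1)C(C)(C)CCCC1(C)OCCO1
F2 | step 7 | (4S)-4-[2-methyl-5-(2-methyl-1,3-dioxolan-2-yl)pentan-2-yl]cyclohex-2-en-1-one | O=C1C=C[C@H](CC1)C(C)(C)CCCC1(C)OCCO1
F3 | step 7 | (4S)-4-(2-methyl-6-oxoheptan-2-yl)cyclohex-2-en-1-one | O=C1C=C[C@H](CC1)C(C)(C)CCCC(C)=O
F4 | step 7 | (4aR,5R,9aS)-5-hydroxy-5,9,9-trimethyl-1,2,4,4a,5,6,7,8,9,9a-decahydro-3H-benzo[7]annulen-3-one (cis-fused) | O=C1C[C@@H]2[C@H](CC1)C(C)(C)CCC[C@@]2(C)O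
F5 | step 7 | (4aR,5R,9aS)-5,9,9-trimethyl-5-(triethylsilyloxy)-1,2,4,4a,5,6,7,8,9,9a-decahydro-3H-benzo[7]annulen-3-one | O=C1C[C@@H]2[C@H](CC1)C(C)(C)CCC[C@@]2(C)O[Si](CC)(CC)CC
F6 | step 7 | lithium (4aR,5R,9aS)-5,9,9-trimethyl-5-(triethylsilyloxy)-4,4a,5,6,7,8,9,9a-octahydro-1H-benzo[7]annulen-3-olate (not isolated) | [Li+].[O-]C=1C[C@@H]2[C@H](CC=1)C(C)(C)CCC[C@@]2(C)O[Si](CC)(CC)CC
F7 | step 7 | (4aR,5R,9aS)-2,5,9,9-tetramethyl-5-(triethylsilyloxy)-1,2,4,4a,5,6,7,8,9,9a-decahydro-3H-benzo[7]annulen-3-one (C6 undefined) | O=C1C[C@@H]2[C@H](CC1C)C(C)(C)CCC[C@@]2(C)O[Si](CC)(CC)CC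
F8 | step 7 | [(4aR,5R,9aS)-2,5,9,9-tetramethyl-5-(triethylsilyloxy)-4,4a,5,6,7,8,9,9a-octahydro-1H-benzo[7]annulen-3-yl]oxy(trimethyl)silane | C[Si](C)(C)OC=1C[C@@H]2[C@H](CC=1C)C(C)(C)CCC[C@@]2(C)O[Si](CC)(CC)CC
F9 | step 7 | (4aR,5R,9aS)-2,5,9,9-tetramethyl-5-(triethylsilyloxy)-4,4a,5,6,7,8,9,9a-octahydro-3H-benzo[7]annulen-3-one (cis-fused enone) | O=C1C[C@@H]2[C@H](C=C1C)C(C)(C)CCC[C@@]2(C)O[Si](CC)(CC)CC
F10 | step 1 | 6-methylhept-5-en-2-ol (racemic) | CC(O)CCC=C(C)C
F11 | step 1 | 4-(6-hydroxy-2-methylheptan-2-yl)phenol (racemic) | CC(O)CCCC(C)(C)c1ccc(O)cc1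
F12 | step 3 | 4-[2-methyl-5-(2-methyl-1,3-dioxolan-2-yl)pentan-2-yl]cyclohexan-1-ol (cis and trans) | CC1(CCCC(C)(C)C2CCC(O)CC2)OCCO1
F13 | step 4 | racemic trimethyl({4-[2-methyl-5-(2-methyl-1,3-dioxolan-2-yl)pentan-2-yl]cyclohex-1-en-1-yl}oxy)silane | C[Si](C)(C)OC1=CCC(CC1)C(C)(C)CCCC1(C)OCCO1
F14 | step 4 | racemic 4-[2-methyl-5-(2-methyl-1,3-dioxolan-2-yl)pentan-2-yl]cyclohex-2-en-1-one | O=C1C=CC(CC1)C(C)(C)CCCC1(C)OCCO1
F15 | step 4 | (4R)-1-{[(S)-N-methyl-S-phenylsulfonimidoyl]methyl}-4-[2-methyl-5-(2-methyl-1,3-dioxolan-2-yl)pentan-2-yl]cyclohex-2-en-1-ol (carbinol centre as formed) | CN=[S@](=O)(CC1(O)C=C[C@@H](CC1)C(C)(C)CCCC1(C)OCCO1)c1ccccc1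
F16 | step 9 | [(4aR,5R,9aR)-5,9,9-trimethyl-5-(triethylsilyloxy)-4,4a,5,6,7,8,9,9a-octahydro-1H-benzo[7]annulen-3-yl]oxy(trimethyl)silane | C[Si](C)(C)OC=1C[C@@H]2[C@@H](CC=1)C(C)(C)CCC[C@@]2(C)O[Si](CC)(CC)CC
F17 | step 9 | (4aR,5R,9aR)-5,9,9-trimethyl-5-(triethylsilyloxy)-4,4a,5,6,7,8,9,9a-octahydro-3H-benzo[7]annulen-3-one | O=C1C[C@@H]2[C@@H](C=C1)C(C)(C)CCC[C@@]2(C)O[Si](CC)(CC)CC
F18 | step 9 | (4aR,5R,9aS)-2-iodo-5,9,9-trimethyl-5-(triethylsilyloxy)-4,4a,5,6,7,8,9,9a-octahydro-3H-benzo[7]annulen-3-one | O=C1C[C@@H]2[C@@H](C=C1I)C(C)(C)CCC[C@@]2(C)O[Si](CC)(CC)CC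
F19 | step 14 | (3R,4aR,5R,9aR)-2,5,9,9-tetramethyl-5-(triethylsilyloxy)-4,4a,5,6,7,8,9,9a-octahydro-3H-benzo[7]annulen-3-ol | O[C@@H]1C[C@@H]2[C@@H](C=C1C)C(C)(C)CCC[C@@]2(C)O[Si](CC)(CC)CC
A1 | alternative 1 | 2-[(2R,3Z)-2-(tert-butyldimethylsilyloxy)-4-iodo-3-methylbut-3-en-1-yl]-4,4-dimethylcyclohept-2-en-1-one | CC(C)(C)[Si](C)(C)O[C@H](CC1=CC(C)(C)CCCC1=O)/C(C)=C\I
A2 | alternative 1 | trans-fused bicyclic C11 ketone with C1 silyl ether | CC(C)(C)[Si](C)(C)O[C@@H]1C[C@@H]2[C@@H](C=C1C)C(C)(C)CCCC2=O
A3 | alternative 2 | (2E,6E)-farnesyl diphosphate | CC(C)=CCC/C(C)=C/CC/C(C)=C/COP(=O)(O)OP(=O)(O)O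
A4 | alternative 2 | 1-deoxy core alcohol (trans-fused, C11 tertiary alcohol, C5=C6 alkene) | C1C[C@@H]2[C@@H](C=C1C)C(C)(C)CCC[C@@]2(C)O
A5 | alternative 3 | (2R)-6-chloro-6-methyl-2-[(1R)-4-methylcyclohexa-2,4-dien-1-yl]heptan-2-yl trifluoroacetate | CC1=CC[C@H](C=C1)[C@](C)(OC(=O)C(F)(F)F)CCCC(C)(C)Cl
A6 | alternative 3 | silver 3-acetoxy-4-methoxybenzoate (monovalent silver) | COc1ccc(C([O-])=O)cc1OC(C)=O.[Ag+]
A7 | alternative 3 | target carrying an aryl acetate and a C11 trifluoroacetate | COc1ccc(C(=O)O[C@@H]2C[C@@H]3[C@@H](C=C2C)C(C)(C)CCC[C@@]3(C)OC(=O)C(F)(F)F)cc1OC(C)=O
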